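Remark: the stereodescriptors are used exactly as written. 5R together with 10R puts C4 (on C5) and C1 (on C10) on opposite faces of ring 2, so the ether is an inside–outside (trans-bridged) 11-oxabicyclo[4.4.1]undecane with the C5 hydrogen inside, and the route is designed for that isomer.

## The problem

The target 39 is a germacranolide in which the ten-membered carbocycle C1–C10 is spanned by an ether oxygen between C5 and C10. The oxygen divides the carbocycle into two oxepanes, ring 1 (O, C5, C4, C3, C2, C1, C10) and ring 2 (O, C5, C6, C7, C8, C9, C10). An α-methylene-γ-lactone (ring 3: O, C6, C7, C11, C12, with C13 as the methylene) is cis-fused to ring 2 at C6–C7, C14 is the methyl on C10 and C15 the acetoxymethyl on C4. Because C5 and C10 are both R, the two carbon bridges leave the bridgeheads on opposite faces: whichever oxepane is closed second must be closed against the strain of an inside–outside bicycle, and once the bicycle exists no reagent can reach C5 from inside. Of the seven stereocentres (3R, 4R, 5R, 6R, 7R, 8R, 10R), C10 is quaternary and insulated by methylene groups, so it cannot be induced and is best bought; C3/C4 are an adjacent pair that one aldol can set; C5/C6 are a vicinal pair; C6 can direct C7 through the cis ring fusion, and the lactone face can direct C8. Four features will not survive rough treatment, so the acyl groups and the methylene belong at the end: the methylene lactone (a Michael acceptor that isomerises into the ring if C8 is a ketone), the (Z)-2-(acetoxymethyl)but-2-enoate (the less stable geometry), the two primary acetates beside a free C3 hydroxyl, and an O8 cis to C11 that can relactonise under base. The feature that opens the way is that C5 (ether bridgehead) and C6 (lactone oxygen) are vicinal oxygen-bearing carbons with the relative configuration of an anti opening of a cis-C5,C6-epoxide, while the C10 oxygen is a tertiary hydroxyl six atoms from C5: ring 1 can be closed by a stereospecific 7-exo epoxide opening while the molecule is still monocyclic and strain-free.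

## Retrosynthesis

**Peripheral esters.** The two primary acetate C–O bonds of 39 are cut to give triol 38, and the C8–O acyl bond is cut through tris-silyl ether 37 to alcohol 31 and acid 36. Cutting the acetates before the C8 ester lets the Z-acid travel as a silyl ether, so one fluoride step uncovers O3, O15 and the side-chain hydroxyl and one selective acetylation finishes. The forward steps must acylate a hindered secondary alcohol without isomerising the Z alkene and must tell primary from secondary hydroxyl. Acid 36 is cut at its carboxyl carbon to vinyl iodide 35, which goes back through alcohol 34 and iodoenal 33 to crotonaldehyde 32; the alkene geometry is fixed at the iodination and only has to be retained.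

**C11=C13.** The exocyclic double bond of 31 is cut, through Mannich base 29, to the 13-nor lactone 28. Carrying C13 through the ring closure would expose an acrylate to the reducing conditions; adding it afterwards needs only a lactone enolate. The forward reaction must tolerate the free C8 hydroxyl.

**C8 configuration.** No bond is cut here; the C8 carbinol of 28 is traced to ketone 27 and on to the epimeric alcohol 26. This relieves the ring closure of any duty at C8 and hands the centre to a hydride reduction steered by the finished ring system.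

**C7–C8, ring 2.** The C7–C8 bond of 26 is cut to give aldehyde 25, a monocyclic oxepane carrying a butenolide. Cutting C6–C7 instead would force the closure to create C6 as well, and cutting an ether bond of ring 2 would undo what ring 1 sets. This cut leaves C5, C6 and C10 fixed and asks only for C7, which a butenolide delivers by geometry because the tether can reach only one of its faces. The forward reaction must close a seven-membered ring into a trans-bridged junction, which calls for an early, irreversible transition state such as a ketyl radical addition. Aldehyde 25 comes from alcohol 24; the lactone C12–O6 bond of 24 is cut to hydroxy enoate 22, and 22 is 21 without its PMB group.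

**O–C5, ring 1 (key).** The O–C5 bond of oxepane 21 is cut to give epoxy alcohol 20. Cutting O–C10 instead would mean substitution at a tertiary carbon and loss of the C10 configuration; here C10 is only the nucleophile and C5 is created by inversion. The precursor is acyclic, and the forward step must choose C5 over C6 and the hydroxyl over every other internal nucleophile.

**Epoxy enoate.** Compound 20 is 19 without its TMS group. The C7=C11 bond of 19 is cut to ylide 17 and, through aldehyde 18, epoxy alcohol 16; removing the epoxide oxygen gives Z-allylic alcohol 15. Alcohol 15 comes from Z-enoate 14, whose C5=C6 bond is cut to aldehyde 12 and phosphonate 13. A reagent-controlled epoxidation of an allylic alcohol is preferred to a direct epoxidation of a dienoate because it names the face independently of the substrate.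

**C3–C4.** Aldehyde 12 is the cleavage product of vinyl compound 11 (bis-silyl ether of diol 10), and 10 comes from aldol adduct 9. The C3–C4 bond of 9 is cut to aldehyde 5 and crotonyl imide 8, itself from oxazolidinone 6 and acid chloride 7. One aldol sets both centres, the imide carbonyl becomes C15 and the vinyl group is a masked C5 aldehyde. The forward reaction is asked for syn selectivity and α-regioselectivity of the dienolate.

**Chiral pool.** Aldehyde 5 goes back through silyl ether 4, PMB ether 3 and diol 2 to (R)-linalool 1: its vinyl group supplies C9 and C8, its prenyl arm C1–C3, and its carbinol carbon is C10 with the required configuration.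

## Roads not taken

**Alternative 1: Criegee ring expansion.** The cut is the C5–C10 bond of a carbocyclic decalin. Acetylation of hydroperoxide A1 would make C10 migrate from C5 to oxygen with retention, break C5–C10 and let acetate trap the bridgehead oxocarbenium ion, giving ketal acetate A2 with rings 1 and 2 and the ether bridge formed at once. In ring construction this road is better than the chosen one: the skeleton is assembled as two six-membered rings with well-understood stereocontrol, and no medium ring is ever closed. Its weak point is C5. It emerges as a ketal carbon, and the bridgehead cation can be approached by acetate, and later by hydride, only from outside the bicycle, whereas 5R with 10R requires the C5 substituent inside (A2 as written carries its acetoxy group in the inside position). The road therefore fits the cis-bridged C5 epimer. The chosen plan sets C5 by inversion on an open chain before any bicycle exists; against the elegance of A1 to A2 it has to set the later closure of a strained ring 2.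

**Alternative 2: intramolecular allylation–lactonisation.** The cut is C6–C7 plus the lactone C–O bond. CrCl2 would turn the allylic bromide of aldehyde A3 into an allylchromium reagent whose γ-carbon C7 adds to the C6 aldehyde, and the alkoxide closes onto C12 to give lactone A4. In end-game economy this road is better: ring 2, the lactone and the exocyclic methylene arise together, and O8 arrives with its configuration, so neither the C8 redox correction nor the late methylenation is needed. Its weak points lie earlier. A3 still needs ring 1 with C5 in place, so an ether-forming step like the present key step is required anyway. The aldehyde sits on the epimerisable α-alkoxy carbon C5. C6 and C7 are both created in the strained closure, with their relative configuration depending on allylmetal geometry and on Felkin versus chelate control, and nothing fixes them beforehand. The chosen plan fixes C6 together with C5 in the epoxide and C7 through the butenolide fusion, and pays with about four more steps after ring closure.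

**Alternative 3: chromium-templated [6π+4π] cycloaddition.** The cut is C5–C6 and C9–C10. Irradiation of the Cr(CO)3 oxepin complex A5 with diene A6 would join the triene termini to the diene termini and, after decomplexation, give adduct A7. This is the most convergent road by a wide margin: ring 2 and the ten-membered ring come from two flat pieces in one step, with O6, the C7 acetic ester arm and O8 already placed. For this target it fails on topology: the cycloaddition is suprafacial on the triene, so both new bonds form on the same face and the C5 hydrogen and C10 methyl both end up outside, not in the inside–outside arrangement written for A7. Further weak points are a quaternary centre formed at a methyl-bearing terminus, a labile oxepin complex that is planar-chiral and therefore racemic, and C3 and C4 still to be set on a ring diene. The chosen plan is much longer, but each stereocentre has a named control element and the C5/C10 relationship is free of topological constraint.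

Key step: step 15

## Route

Step 1
Reactants: 1 (R)-linalool
Product: 2 (3R)-3,7-dimethyloct-6-ene-1,3-diol
Conditions: 9-BBN (2.2 equiv), THF, 0 °C to rt; then NaOH (aq), H2O2, 0 °C
Reagents that add atoms: hydrogen peroxide, OO
Why: Hydroboration–oxidation; 9-BBN adds to the monosubstituted vinyl group much faster than to the trisubstituted alkene and places boron on the terminal carbon, so C8 becomes a primary alcohol and C10 is untouched.

Step 2
Reactants: 2 (3R)-3,7-dimethyloct-6-ene-1,3-diol
Product: 3 (3R)-1-[(4-methoxybenzyl)oxy]-3,7-dimethyloct-6-en-3-ol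
Conditions: NaH (1.05 equiv), 4-methoxybenzyl chloride, Bu4NI (cat.), THF/DMF, 0 °C to rt
Reagents that add atoms: 4-methoxybenzyl chloride, COc1ccc(CCl)cc1
Why: Williamson etherification; the primary alkoxide is alkylated far faster than the hindered tertiary one.

Step 3
Reactants: 3 (3R)-1-[(4-methoxybenzyl)oxy]-3,7-dimethyloct-6-en-3-ol
Product: 4 tertiary TMS ether of 3
Conditions: TMSOTf, 2,6-lutidine, CH2Cl2, −78 °C
Reagents that add atoms: trimethylsilyl trifluoromethanesulfonate, C[Si](C)(C)OS(=O)(=O)C(F)(F)F
Why: Silylation of the tertiary alcohol; it prevents the 4-hydroxy aldehyde of step 4 from closing to a lactol, and a tertiary TMS ether can later be removed without touching TBS ethers.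

Step 4
Reactants: 4 tertiary TMS ether of 3
Product: 5 (4R)-6-[(4-methoxybenzyl)oxy]-4-methyl-4-[(trimethylsilyl)oxy]hexanal
Conditions: OsO4 (2 mol %), NaIO4, 2,6-lutidine, dioxane/H2O, rt
Reagents that add atoms: sodium periodate, [Na+].[O-]I(=O)(=O)=O
Why: Lemieux–Johnson cleavage of the only alkene gives the C3 aldehyde; the lutidine buffer protects the TMS ether and the PMB ether is inert to these conditions.

Step 5
Reactants: 6 (4S)-4-benzyl-1,3-oxazolidin-2-one; 7 (2E)-but-2-enoyl chloride
Product: 8 (4S)-4-benzyl-3-[(2E)-but-2-enoyl]-1,3-oxazolidin-2-one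
Conditions: n-BuLi, THF, −78 °C; then 7, −78 to 0 °C
Reagents that add atoms: none
Why: N-acylation of the lithiated oxazolidinone, the standard preparation of Evans imides.

Step 6
Reactants: 5 (4R)-6-[(4-methoxybenzyl)oxy]-4-methyl-4-[(trimethylsilyl)oxy]hexanal; 8 (4S)-4-benzyl-3-[(2E)-but-2-enoyl]-1,3-oxazolidin-2-one
Product: 9 syn-aldol adduct with α-vinyl group
Conditions: 8, Bu2BOTf, Et3N, CH2Cl2, −78 to 0 °C; then 5, −78 to 0 °C; then pH 7 buffer, MeOH, H2O2
Reagents that add atoms: none
Why: Evans syn-aldol of the boron dienolate formed by γ-deprotonation of the crotonyl imide; reaction at the α-carbon through a Zimmerman–Traxler chair sets C3 and C4 together, and the (S)-benzyl auxiliary chooses the enolate face (2S,3R in the adduct).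

Step 7
Reactants: 9 syn-aldol adduct with α-vinyl group
Product: 10 (2R,3R,6R)-2-ethenyl-8-[(4-methoxybenzyl)oxy]-6-methyl-6-[(trimethylsilyl)oxy]octane-1,3-diol
Conditions: LiBH4, MeOH (1 equiv), THF, 0 °C
Reagents that add atoms: none
Why: Reductive cleavage of the imide turns its carbonyl into the C15 primary alcohol and releases the auxiliary; the β-hydroxyl needs no protection.

Step 8
Reactants: 10 (2R,3R,6R)-2-ethenyl-8-[(4-methoxybenzyl)oxy]-6-methyl-6-[(trimethylsilyl)oxy]octane-1,3-diol
Product: 11 bis-TBS ether of 10
Conditions: TBSOTf (2.5 equiv), 2,6-lutidine, CH2Cl2, −78 to 0 °C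
Reagents that add atoms: tert-butyldimethylsilyl trifluoromethanesulfonate, CC(C)(C)[Si](C)(C)OS(=O)(=O)C(F)(F)F
Why: Silylation of O3 and O15 in one operation; both groups stay until step 29.

Step 9
Reactants: 11 bis-TBS ether of 10
Product: 12 C5 aldehyde
Conditions: OsO4 (2 mol %), NaIO4, 2,6-lutidine, dioxane/H2O, rt
Reagents that add atoms: sodium periodate, [Na+].[O-]I(=O)(=O)=O
Why: Lemieux–Johnson cleavage of the vinyl group, the only alkene present; the α-branched β-silyloxy aldehyde is taken on at once to avoid epimerisation at C4.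

Step 10
Reactants: 12 C5 aldehyde; 13 methyl bis(2,2,2-trifluoroethyl)phosphonoacetate
Product: 14 (Z)-enoate
Conditions: KHMDS, 18-crown-6, THF, −78 °C
Reagents that add atoms: none
Why: Still–Gennari olefination; the trifluoroethyl phosphonate gives the Z-alkene under kinetic control, and the weakly basic anion does not epimerise C4.

Step 11
Reactants: 14 (Z)-enoate
Product: 15 (Z)-allylic alcohol
Conditions: i-Bu2AlH (2.5 equiv), CH2Cl2, −78 °C; Rochelle salt work-up
Reagents that add atoms: none
Why: 1,2-Reduction of the enoate to the allylic alcohol with retention of the Z geometry; silyl and PMB ethers are inert.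

Step 12
Reactants: 15 (Z)-allylic alcohol
Product: 16 cis-epoxy alcohol
Conditions: Ti(OiPr)4, D-(−)-diisopropyl tartrate, t-BuOOH, 4 Å molecular sieves, CH2Cl2, −20 °C
Reagents that add atoms: tert-butyl hydroperoxide, CC(C)(C)OO
Why: Sharpless asymmetric epoxidation; the D-(−)-tartrate delivers oxygen to the face that gives the (2R,3S)-cis-epoxy alcohol (C6 R, C5 S), and this is also the face opposite the larger C3 branch in the allylic-strain-minimised conformer of the Z-alkene, so reagent and substrate control are matched.

Step 13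
Reactants: 16 cis-epoxy alcohol; 17 methyl (triphenylphosphoranylidene)acetate
Product: 19 cis-epoxy (E)-enoate with C10 TMS ether, via cis-epoxy aldehyde 18 (not isolated)
Conditions: Dess–Martin periodinane, NaHCO3, CH2Cl2, 0 °C; then 17, rt
Reagents that add atoms: none
Why: Buffered Dess–Martin oxidation gives the sensitive cis-epoxy aldehyde, which is trapped in the same flask by the stabilised ylide (Wittig olefination) to give the E-enoate; the E geometry is wanted because it keeps the ester carbonyl away from the epoxide in step 15.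

Step 14
Reactants: 19 cis-epoxy (E)-enoate with C10 TMS ether
Product: 20 cis-C5,C6-epoxy (E)-enoate with free C10 tertiary alcohol
Conditions: K2CO3 (0.2 equiv), MeOH, 0 °C
Reagents that add atoms: none
Why: Base-catalysed methanolysis cleaves the TMS ether much faster than TBS ethers; catalytic carbonate at 0 °C should neither add methanol to the enoate nor open the epoxide.

Step 15
Reactants: 20 cis-C5,C6-epoxy (E)-enoate with free C10 tertiary alcohol
Product: 21 ring 1 oxepane with free C6 hydroxyl
Conditions: CSA (0.2 equiv), CH2Cl2, 0 °C to rt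
Reagents that add atoms: none
Why: CSA protonates the epoxide oxygen and the C10 hydroxyl attacks C5 from the side opposite the C5–O bond; loss of a proton gives the oxepane and leaves the former epoxide oxygen as the free C6 hydroxyl. The closest known reaction type is the acid-promoted exo-selective cyclisation of hydroxy epoxides to tetrahydropyrans and oxepanes. Ring 1 closes in the 7-exo-tet mode. C5 is the one new stereocentre: SN2 inversion of the 5S epoxide carbon gives 5R, so it is controlled by the tartrate-derived epoxide of step 12, while C6 keeps its configuration and no bond at C10 is broken. The step needs attack at C5 instead of C6: the 8-endo path is disfavoured by ring size, and the E-enoate withdraws electron density from C6 so that no allylic cation character develops there. It also needs the hydroxyl to be the only internal nucleophile: the E geometry holds the ester carbonyl away from the epoxide, and the silyl ether oxygens at C3 and C15 could react only in 4-exo or 5-endo modes. Because ring 2 does not exist yet, the trans relationship of the C6 and C9 arms across the ring oxygen, which later becomes the inside–outside junction, is set here without strain.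

Step 16
Reactants: 21 ring 1 oxepane with free C6 hydroxyl
Product: 22 C6,C8-diol (E)-enoate
Conditions: DDQ, CH2Cl2/pH 7 buffer, 0 °C to rt
Reagents that add atoms: none
Why: Oxidative cleavage of the PMB ether; TBS ethers and the electron-poor allylic alcohol are inert, and removing the anisyl chromophore leaves the enoate as the only absorber for step 17.

Step 17
Reactants: 22 C6,C8-diol (E)-enoate
Product: 24 butenolide with free C8 hydroxyl, via (Z)-enoate 23 (not isolated)
Conditions: hν (254 nm), MeCN (0.01 M), PPTS (cat.), rt
Reagents that add atoms: none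
Why: Photochemical E to Z isomerisation of the enoate followed by lactonisation; only the Z isomer can reach the C6 hydroxyl, so acid-catalysed ring closure drains the photostationary mixture to the butenolide, which also protects O6.

Step 18
Reactants: 24 butenolide with free C8 hydroxyl
Product: 25 butenolide C8 aldehyde
Conditions: Dess–Martin periodinane, NaHCO3, CH2Cl2, 0 °C to rt
Reagents that add atoms: none
Why: Dess–Martin oxidation of the only free hydroxyl; non-basic conditions avoid β-elimination of the ring oxygen from the β-alkoxy aldehyde and epimerisation of the butenolide at C6.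

Step 19
Reactants: 25 butenolide C8 aldehyde
Product: 26 tricyclic lactone with 8S hydroxyl
Conditions: SmI2 (3 equiv), HMPA, t-BuOH (2 equiv), THF (0.005 M), −78 to −40 °C
Reagents that add atoms: none
Why: Ketyl–olefin reductive cyclisation: divalent samarium reduces the aldehyde to a ketyl that adds 7-exo-trig to C7 of the butenolide, closing ring 2 as the trans-bridged bicycle, and the α-lactone radical is reduced and protonated. The tether can reach only the butenolide face syn to C5, which makes the lactone cis-fused and C7 R; the samarium-bound oxygen should turn away from the lactone and give the 8S alcohol shown. Either C8 epimer is acceptable because step 20 erases this centre.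

Step 20
Reactants: 26 tricyclic lactone with 8S hydroxyl
Product: 27 C8 ketone
Conditions: Dess–Martin periodinane, NaHCO3, CH2Cl2, 0 °C
Reagents that add atoms: none
Why: Dess–Martin oxidation converges both C8 epimers on one ketone under non-basic conditions, which should avoid β-elimination of the lactone oxygen and epimerisation at C7.

Step 21
Reactants: 27 C8 ketone
Product: 28 tricyclic lactone with 8R hydroxyl
Conditions: NaBH4, CeCl3·7H2O, MeOH/THF, −78 °C
Reagents that add atoms: none
Why: Luche-type carbonyl reduction at low temperature; hydride should approach C8 from the face opposite the cis-fused lactone carbon C11 and the C10 methyl group, which places O8 cis to C11 (8R), and the lactone carbonyl is not reduced under these conditions.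

Step 22
Reactants: 28 tricyclic lactone with 8R hydroxyl
Product: 29 C13 Mannich base
Conditions: LiHMDS (2.5 equiv), THF, −78 °C (inverse addition); then Me2N=CH2 iodide, −78 to 0 °C
Reagents that add atoms: N,N-dimethylmethyleneiminium iodide, C=[N+](C)C.[I-]
Why: Mannich reaction of the lactone enolate (formed as the dianion with the C8 alkoxide) with Eschenmoser's salt introduces C13; adding the substrate to excess base forms the enolate before the alkoxide can attack the lactone carbonyl, and the configuration at C11 is irrelevant.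

Step 23
Reactants: 29 C13 Mannich base
Product: 31 α-methylene lactone with free C8 hydroxyl, via methiodide 30 (not isolated)
Conditions: MeI, MeOH, rt; then NaHCO3 (aq), CH2Cl2
Reagents that add atoms: none
Why: Exhaustive N-methylation followed by Hofmann-type elimination of trimethylamine under bicarbonate gives the exocyclic methylene without strong base.

Step 24
Reactants: 32 (2E)-but-2-enal
Product: 33 (2Z)-2-iodobut-2-enal
Conditions: I2, K2CO3, DMAP (cat.), THF/H2O, rt
Reagents that add atoms: iodine, [I][I]
Why: α-Iodination of an enal by conjugate addition of DMAP, iodination of the enolate and elimination (Baylis–Hillman-type sequence); elimination gives the Z isomer with iodine cis to the methyl group.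

Step 25
Reactants: 33 (2Z)-2-iodobut-2-enal
Product: 34 (2Z)-2-iodobut-2-en-1-ol
Conditions: NaBH4, MeOH, 0 °C
Reagents that add atoms: none
Why: 1,2-Reduction of the aldehyde; the vinyl iodide and the alkene geometry are unaffected.

Step 26
Reactants: 34 (2Z)-2-iodobut-2-en-1-ol
Product: 35 TBS ether of 34
Conditions: TBSCl, imidazole, CH2Cl2, rt
Reagents that add atoms: tert-butyldimethylsilyl chloride, CC(C)(C)[Si](C)(C)Cl
Why: Standard silylation of a primary alcohol; the protecting group matches those on the core so that step 29 removes all of them together.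

Step 27
Reactants: 35 TBS ether of 34
Product: 36 (2Z)-2-{[(tert-butyldimethylsilyl)oxy]methyl}but-2-enoic acid
Conditions: t-BuLi (2.1 equiv), Et2O, −78 °C; then CO2; aq. NaHSO4 work-up
Reagents that add atoms: carbon dioxide, O=C=O
Why: Iodine–lithium exchange of a vinyl iodide proceeds with retention and the vinyllithium is configurationally stable at −78 °C, so carboxylation places the carboxyl group cis to the methyl group, as in the classical route to angelic acid.

Step 28
Reactants: 31 α-methylene lactone with free C8 hydroxyl; 36 (2Z)-2-{[(tert-butyldimethylsilyl)oxy]methyl}but-2-enoic acid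
Product: 37 C8 ester, tris-TBS ether
Conditions: 36, 2,4,6-trichlorobenzoyl chloride, Et3N, toluene, rt; then 31, DMAP, toluene, rt
Reagents that add atoms: none
Why: Yamaguchi esterification through the mixed anhydride; the hindered trichlorobenzoyl carbonyl directs the alcohol to the acyl group of 36, and a short reaction at room temperature with little DMAP should preserve the Z geometry and the methylene lactone.

Step 29
Reactants: 37 C8 ester, tris-TBS ether
Product: 38 triol
Conditions: HF·pyridine, pyridine, THF, 0 °C to rt
Reagents that add atoms: none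
Why: Fluoride-mediated desilylation under buffered, mildly acidic conditions removes all three TBS groups without acyl migration and without harming the esters, the methylene lactone or the ether bridge.

Step 30
Reactants: 38 triol
Product: 39 target
Conditions: AcCl (2.2 equiv), 2,4,6-collidine, CH2Cl2, −78 °C
Reagents that add atoms: acetyl chloride, CC(Cl)=O
Why: Selective acylation; acetyl chloride with the hindered base collidine at low temperature acetylates the two primary hydroxyls much faster than the secondary C3 hydroxyl flanked by C4.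

## Compound list

1 | (R)-linalool, (3R)-3,7-dimethylocta-1,6-dien-3-ol | C=C[C@](C)(O)CCC=C(C)C | starting material
2 | (3R)-3,7-dimethyloct-6-ene-1,3-diol | OCC[C@](C)(O)CCC=C(C)C | intermediate
3 | (3R)-1-[(4-methoxybenzyl)oxy]-3,7-dimethyloct-6-en-3-ol | COc1ccc(COCC[C@](C)(O)CCC=C(C)C)cc1 | intermediate
4 | {[(3R)-1-[(4-methoxybenzyl)oxy]-3,7-dimethyloct-6-en-3-yl]oxy}trimethylsilane | COc1ccc(COCC[C@](C)(O[Si](C)(C)C)CCC=C(C)C)cc1 | intermediate
5 | (4R)-6-[(4-methoxybenzyl)oxy]-4-methyl-4-[(trimethylsilyl)oxy]hexanal | COc1ccc(COCC[C@](C)(O[Si](C)(C)C)CCC=O)cc1 | intermediate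
6 | (4S)-4-benzyl-1,3-oxazolidin-2-one | O=C1OC[C@H](Cc2ccccc2)N1 | starting material
7 | (2E)-but-2-enoyl chloride | C/C=C/C(Cl)=O | starting material
8 | (4S)-4-benzyl-3-[(2E)-but-2-enoyl]-1,3-oxazolidin-2-one | C/C=C/C(=O)N1[C@@H](Cc2ccccc2)COC1=O | intermediate
9 | (4S)-4-benzyl-3-{(2S,3R,6R)-2-ethenyl-3-hydroxy-8-[(4-methoxybenzyl)oxy]-6-methyl-6-[(trimethylsilyl)oxy]octanoyl}-1,3-oxazolidin-2-one | C=C[C@H](C(=O)N1[C@@H](Cc2ccccc2)COC1=O)[C@H](O)CC[C@@](C)(O[Si](C)(C)C)CCOCc1ccc(OC)cc1 | intermediate
10 | (2R,3R,6R)-2-ethenyl-8-[(4-methoxybenzyl)oxy]-6-methyl-6-[(trimethylsilyl)oxy]octane-1,3-diol | C=C[C@H](CO)[C@H](O)CC[C@@](C)(O[Si](C)(C)C)CCOCc1ccc(OC)cc1 | intermediate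
11 | (3R,4R,7R)-4-[(tert-butyldimethylsilyl)oxy]-3-{[(tert-butyldimethylsilyl)oxy]methyl}-9-[(4-methoxybenzyl)oxy]-7-methyl-7-[(trimethylsilyl)oxy]non-1-ene | C=C[C@H](CO[Si](C)(C)C(C)(C)C)[C@H](O[Si](C)(C)C(C)(C)C)CC[C@@](C)(O[Si](C)(C)C)CCOCc1ccc(OC)cc1 | intermediate
12 | (2R,3R,6R)-3-[(tert-butyldimethylsilyl)oxy]-2-{[(tert-butyldimethylsilyl)oxy]methyl}-8-[(4-methoxybenzyl)oxy]-6-methyl-6-[(trimethylsilyl)oxy]octanal | O=C[C@H](CO[Si](C)(C)C(C)(C)C)[C@H](O[Si](C)(C)C(C)(C)C)CC[C@@](C)(O[Si](C)(C)C)CCOCc1ccc(OC)cc1 | intermediate
13 | methyl bis(2,2,2-trifluoroethyl)phosphonoacetate | COC(=O)CP(=O)(OCC(F)(F)F)OCC(F)(F)F | starting material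
14 | methyl (2Z,4R,5R,8R)-5-[(tert-butyldimethylsilyl)oxy]-4-{[(tert-butyldimethylsilyl)oxy]methyl}-10-[(4-methoxybenzyl)oxy]-8-methyl-8-[(trimethylsilyl)oxy]dec-2-enoate | COC(=O)/C=C\[C@H](CO[Si](C)(C)C(C)(C)C)[C@H](O[Si](C)(C)C(C)(C)C)CC[C@@](C)(O[Si](C)(C)C)CCOCc1ccc(OC)cc1 | intermediate
15 | (2Z,4R,5R,8R)-5-[(tert-butyldimethylsilyl)oxy]-4-{[(tert-butyldimethylsilyl)oxy]methyl}-10-[(4-methoxybenzyl)oxy]-8-methyl-8-[(trimethylsilyl)oxy]dec-2-en-1-ol | OC/C=C\[C@H](CO[Si](C)(C)C(C)(C)C)[C@H](O[Si](C)(C)C(C)(C)C)CC[C@@](C)(O[Si](C)(C)C)CCOCc1ccc(OC)cc1 | intermediate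
16 | [(2R,3S)-3-{(2S,3R,6R)-1,3-bis[(tert-butyldimethylsilyl)oxy]-8-[(4-methoxybenzyl)oxy]-6-methyl-6-[(trimethylsilyl)oxy]octan-2-yl}oxiran-2-yl]methanol | OC[C@H]1O[C@H]1[C@H](CO[Si](C)(C)C(C)(C)C)[C@H](O[Si](C)(C)C(C)(C)C)CC[C@@](C)(O[Si](C)(C)C)CCOCc1ccc(OC)cc1 | intermediate
17 | methyl (triphenylphosphoranylidene)acetate | COC(=O)C=P(c1ccccc1)(c1ccccc1)c1ccccc1 | starting material
18 | (2S,3S)-3-{(2S,3R,6R)-1,3-bis[(tert-butyldimethylsilyl)oxy]-8-[(4-methoxybenzyl)oxy]-6-methyl-6-[(trimethylsilyl)oxy]octan-2-yl}oxirane-2-carbaldehyde | O=C[C@H]1O[C@H]1[C@H](CO[Si](C)(C)C(C)(C)C)[C@H](O[Si](C)(C)C(C)(C)C)CC[C@@](C)(O[Si](C)(C)C)CCOCc1ccc(OC)cc1 | intermediate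
19 | methyl (2E)-3-[(2R,3S)-3-{(2S,3R,6R)-1,3-bis[(tert-butyldimethylsilyl)oxy]-8-[(4-methoxybenzyl)oxy]-6-methyl-6-[(trimethylsilyl)oxy]octan-2-yl}oxiran-2-yl]prop-2-enoate | COC(=O)/C=C/[C@H]1O[C@H]1[C@H](CO[Si](C)(C)C(C)(C)C)[C@H](O[Si](C)(C)C(C)(C)C)CC[C@@](C)(O[Si](C)(C)C)CCOCc1ccc(OC)cc1 | intermediate
20 | methyl (2E)-3-[(2R,3S)-3-{(2S,3R,6R)-1,3-bis[(tert-butyldimethylsilyl)oxy]-6-hydroxy-8-[(4-methoxybenzyl)oxy]-6-methyloctan-2-yl}oxiran-2-yl]prop-2-enoate | COC(=O)/C=C/[C@H]1O[C@H]1[C@H](CO[Si](C)(C)C(C)(C)C)[C@H](O[Si](C)(C)C(C)(C)C)CC[C@@](C)(O)CCOCc1ccc(OC)cc1 | intermediate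
21 | methyl (2E,4R)-4-[(2R,3S,4R,7R)-4-[(tert-butyldimethylsilyl)oxy]-3-{[(tert-butyldimethylsilyl)oxy]methyl}-7-{2-[(4-methoxybenzyl)oxy]ethyl}-7-methyloxepan-2-yl]-4-hydroxybut-2-enoate | COC(=O)/C=C/[C@@H](O)[C@@H]1O[C@](C)(CC[C@@H](O[Si](C)(C)C(C)(C)C)[C@H]1CO[Si](C)(C)C(C)(C)C)CCOCc1ccc(OC)cc1 | intermediate
22 | methyl (2E,4R)-4-[(2R,3S,4R,7R)-4-[(tert-butyldimethylsilyl)oxy]-3-{[(tert-butyldimethylsilyl)oxy]methyl}-7-(2-hydroxyethyl)-7-methyloxepan-2-yl]-4-hydroxybut-2-enoate | COC(=O)/C=C/[C@@H](O)[C@@H]1O[C@](C)(CC[C@@H](O[Si](C)(C)C(C)(C)C)[C@H]1CO[Si](C)(C)C(C)(C)C)CCO | intermediate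
23 | (2Z) isomer of 22 | COC(=O)/C=C\[C@@H](O)[C@@H]1O[C@](C)(CC[C@@H](O[Si](C)(C)C(C)(C)C)[C@H]1CO[Si](C)(C)C(C)(C)C)CCO | intermediate
24 | (5R)-5-[(2R,3S,4R,7R)-4-[(tert-butyldimethylsilyl)oxy]-3-{[(tert-butyldimethylsilyl)oxy]methyl}-7-(2-hydroxyethyl)-7-methyloxepan-2-yl]furan-2(5H)-one | O=C1C=C[C@@H](O1)[C@@H]2O[C@](C)(CC[C@@H](O[Si](C)(C)C(C)(C)C)[C@H]2CO[Si](C)(C)C(C)(C)C)CCO | intermediate
25 | (5R)-5-[(2R,3S,4R,7R)-4-[(tert-butyldimethylsilyl)oxy]-3-{[(tert-butyldimethylsilyl)oxy]methyl}-7-methyl-7-(2-oxoethyl)oxepan-2-yl]furan-2(5H)-one | O=C1C=C[C@@H](O1)[C@@H]2O[C@](C)(CC[C@@H](O[Si](C)(C)C(C)(C)C)[C@H]2CO[Si](C)(C)C(C)(C)C)CC=O | intermediate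
26 | (3R,4S,5R,6R,7R,8S,10R)-3,15-bis[(tert-butyldimethylsilyl)oxy]-8-hydroxy-5,10-epoxy-13-norgermacran-12,6-olide | C1C(=O)O[C@H]2[C@@H]3O[C@](C)(CC[C@@H](O[Si](C)(C)C(C)(C)C)[C@H]3CO[Si](C)(C)C(C)(C)C)C[C@H](O)[C@@H]12 | intermediate
27 | (3R,4S,5R,6R,7S,10R)-3,15-bis[(tert-butyldimethylsilyl)oxy]-8-oxo-5,10-epoxy-13-norgermacran-12,6-olide | C1C(=O)O[C@H]2[C@@H]3O[C@](C)(CC[C@@H](O[Si](C)(C)C(C)(C)C)[C@H]3CO[Si](C)(C)C(C)(C)C)CC(=O)[C@@H]12 | intermediate
28 | (3R,4S,5R,6R,7R,8R,10R)-3,15-bis[(tert-butyldimethylsilyl)oxy]-8-hydroxy-5,10-epoxy-13-norgermacran-12,6-olide | C1C(=O)O[C@H]2[C@@H]3O[C@](C)(CC[C@@H](O[Si](C)(C)C(C)(C)C)[C@H]3CO[Si](C)(C)C(C)(C)C)C[C@@H](O)[C@@H]12 | intermediate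
29 | (3R,4S,5R,6R,7R,8R,10R)-3,15-bis[(tert-butyldimethylsilyl)oxy]-13-(dimethylamino)-8-hydroxy-5,10-epoxygermacran-12,6-olide, mixture of C11 epimers | CN(C)CC1C(=O)O[C@H]2[C@@H]3O[C@](C)(CC[C@@H](O[Si](C)(C)C(C)(C)C)[C@H]3CO[Si](C)(C)C(C)(C)C)C[C@@H](O)[C@@H]12 | intermediate
30 | N-methyl iodide (trimethylammonium iodide) of 29 | C[N+](C)(C)CC1C(=O)O[C@H]2[C@@H]3O[C@](C)(CC[C@@H](O[Si](C)(C)C(C)(C)C)[C@H]3CO[Si](C)(C)C(C)(C)C)C[C@@H](O)[C@@H]12.[I-] | intermediate
31 | (3R,4S,5R,6R,7R,8R,10R)-3,15-bis[(tert-butyldimethylsilyl)oxy]-8-hydroxy-5,10-epoxygermacr-11(13)-en-12,6-olide | C=C1C(=O)O[C@H]2[C@@H]3O[C@](C)(CC[C@@H](O[Si](C)(C)C(C)(C)C)[C@H]3CO[Si](C)(C)C(C)(C)C)C[C@@H](O)[C@@H]12 | intermediate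
32 | (2E)-but-2-enal (crotonaldehyde) | C/C=C/C=O | starting material
33 | (2Z)-2-iodobut-2-enal | C/C=C(\I)C=O | intermediate
34 | (2Z)-2-iodobut-2-en-1-ol | C/C=C(\I)CO | intermediate
35 | tert-butyl{[(2Z)-2-iodobut-2-en-1-yl]oxy}dimethylsilane | C/C=C(\I)CO[Si](C)(C)C(C)(C)C | intermediate
36 | (2Z)-2-{[(tert-butyldimethylsilyl)oxy]methyl}but-2-enoic acid | C/C=C(\C(=O)O)CO[Si](C)(C)C(C)(C)C | intermediate
37 | (3R,4S,5R,6R,7R,8R,10R)-3,15-bis[(tert-butyldimethylsilyl)oxy]-8-{[(2Z)-2-{[(tert-butyldimethylsilyl)oxy]methyl}but-2-enoyl]oxy}-5,10-epoxygermacr-11(13)-en-12,6-olide | C=C1C(=O)O[C@H]2[C@@H]3O[C@](C)(CC[C@@H](O[Si](C)(C)C(C)(C)C)[C@H]3CO[Si](C)(C)C(C)(C)C)C[C@@H](OC(=O)/C(=C\C)CO[Si](C)(C)C(C)(C)C)[C@@H]12 | intermediate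
38 | (3R,4R,5R,6R,7R,8R,10R)-3,15-dihydroxy-8-{[(2Z)-2-(hydroxymethyl)but-2-enoyl]oxy}-5,10-epoxygermacr-11(13)-en-12,6-olide | C=C1C(=O)O[C@H]2[C@@H]3O[C@](C)(CC[C@@H](O)[C@H]3CO)C[C@@H](OC(=O)/C(=C\C)CO)[C@@H]12 | intermediate
39 | (3R,4R,5R,6R,7R,8R,10R)-15-acetoxy-8-{[(2Z)-2-(acetoxymethyl)but-2-enoyl]oxy}-3-hydroxy-5,10-epoxygermacr-11(13)-en-12,6-olide | C=C1C(=O)O[C@H]2[C@@H]3O[C@](C)(CC[C@@H](O)[C@H]3COC(C)=O)C[C@@H](OC(=O)/C(=C\C)COC(C)=O)[C@@H]12 | target

## Step count and least certain steps

Total: 30 steps. Longest linear sequence: 25 steps from 1 (steps 1–4, 6–23 and 28–30); step 5 and steps 24–27 are side branches.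

**Step 19 (ring 2 closure).** The transition state must already adopt the trans-bridged geometry, so the ketyl may be reduced further to the alcohol or dimerise before it reaches C7, or electron transfer to the butenolide may expel the C6 oxygen. The fallback replaces the ketyl by a longer-lived acyl radical. It sets out from 25: chlorite oxidation (NaClO2, NaH2PO4, 2-methylbut-2-ene) gives carboxylic acid F1, and N-(phenylseleno)phthalimide with PBu3 converts this into Se-phenyl selenoester F2. Slow addition of Bu3SnH and AIBN in hot benzene should generate the acyl radical, which adds 7-exo to C7 of the butenolide. The product is ketone 27, where the route is rejoined, so step 20 is saved.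

**Step 15 (key step).** C5 is flanked by the branched C4, so closure may be slow; a 1,2-hydride shift of the activated epoxide, intermolecular opening, or loss of the primary TBS group could then compete. The fallback keeps the same bond but uses chelation instead of a Brønsted acid. It sets out from 16: buffered HF·pyridine removes the TMS group to give epoxy diol F3. Ti(OiPr)4, bound to the C7 hydroxyl and the epoxide oxygen, directs the C10 hydroxyl to C5 and gives oxepane diol F4. TEMPO with PhI(OAc)2 oxidises the primary hydroxyl to hydroxy aldehyde F5, and olefination with 17 returns to the route at 21.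

**Step 17 (photolactonisation).** The Z-enoate may undergo photochemical deconjugation by 1,5-hydrogen shift and end as the saturated 4-oxo ester, or the lactonisation may be too slow to drain the E/Z mixture. The thermal fallback sets out from 22: PhSeNa (from PhSeSePh and NaBH4 in EtOH) adds to the enoate and acid-catalysed lactonisation gives β-phenylselanyl lactone F6. Oxidation with H2O2 and pyridine triggers selenoxide elimination away from the oxygen-bearing carbon, which returns to the route at 24.

**Step 21 (C8 reduction).** Hydride delivery may show poor facial selectivity and regenerate the 8S alcohol, or the β-acyloxy ketone may lose the lactone oxygen by elimination during handling. The fallback sets out from 26, skips ketone 27 and inverts C8 by substitution: Mitsunobu reaction with 4-nitrobenzoic acid, PPh3 and diisopropyl azodicarboxylate gives the inverted 4-nitrobenzoate F7, and brief methanolysis (K2CO3, MeOH, 0 °C) returns to the route at 28.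

**Step 12 (asymmetric epoxidation).** The hindered Z-allylic alcohol may turn over slowly, with erosion of face selectivity. The fallback epoxidises later, under substrate control only. It sets out from 15: MnO2 oxidation in the presence of ylide 17 passes through (Z)-enal F8 to the (2E,4Z)-dienoate F9. mCPBA should then epoxidise the distal, electron-richer Z-alkene from the face opposite the C3 branch (allylic 1,3-strain). This returns to the route at 19.

**Step 28 (acylation).** Reversible conjugate addition of DMAP or chloride to the activated acid may isomerise the Z-acyl group to the E isomer. The fallback builds the ester carbonyl on the alcohol instead of activating the acid. It sets out from 31 and vinyl iodide 35: Pd(PPh3)4, CO (1 atm) and Et3N effect alkoxycarbonylation with retention of alkene geometry and return to the route at 37, with no new intermediate.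

## Further compounds

F1 | step 19 | carboxylic acid from 25: {(2R,5R,6S,7R)-5-[(tert-butyldimethylsilyl)oxy]-6-{[(tert-butyldimethylsilyl)oxy]methyl}-2-methyl-7-[(2R)-5-oxo-2,5-dihydrofuran-2-yl]oxepan-2-yl}acetic acid | O=C1C=C[C@@H](O1)[C@@H]2O[C@](C)(CC[C@@H](O[Si](C)(C)C(C)(C)C)[C@H]2CO[Si](C)(C)C(C)(C)C)CC(=O)O
F2 | step 19 | Se-phenyl selenoester of F1 | O=C1C=C[C@@H](O1)[C@@H]2O[C@](C)(CC[C@@H](O[Si](C)(C)C(C)(C)C)[C@H]2CO[Si](C)(C)C(C)(C)C)CC(=O)[Se]c3ccccc3
F3 | step 15 | epoxy diol: 16 without its TMS group | OC[C@H]1O[C@H]1[C@H](CO[Si](C)(C)C(C)(C)C)[C@H](O[Si](C)(C)C(C)(C)C)CC[C@@](C)(O)CCOCc1ccc(OC)cc1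
F4 | step 15 | (1R)-1-[(2R,3S,4R,7R)-4-[(tert-butyldimethylsilyl)oxy]-3-{[(tert-butyldimethylsilyl)oxy]methyl}-7-{2-[(4-methoxybenzyl)oxy]ethyl}-7-methyloxepan-2-yl]ethane-1,2-diol | OC[C@@H](O)[C@@H]1O[C@](C)(CC[C@@H](O[Si](C)(C)C(C)(C)C)[C@H]1CO[Si](C)(C)C(C)(C)C)CCOCc1ccc(OC)cc1
F5 | step 15 | α-hydroxy aldehyde from F4 (C7 aldehyde, C6 hydroxyl) | O=C[C@@H](O)[C@@H]1O[C@](C)(CC[C@@H](O[Si](C)(C)C(C)(C)C)[C@H]1CO[Si](C)(C)C(C)(C)C)CCOCc1ccc(OC)cc1
F6 | step 17 | β-phenylselanyl lactone (C7 epimers), saturated analogue of 24 | O=C1CC([Se]c3ccccc3)[C@@H](O1)[C@@H]2O[C@](C)(CC[C@@H](O[Si](C)(C)C(C)(C)C)[C@H]2CO[Si](C)(C)C(C)(C)C)CCO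
F7 | step 21 | 8R 4-nitrobenzoate of 28 | C1C(=O)O[C@H]2[C@@H]3O[C@](C)(CC[C@@H](O[Si](C)(C)C(C)(C)C)[C@H]3CO[Si](C)(C)C(C)(C)C)C[C@@H](OC(=O)c4ccc(cc4)[N+](=O)[O-])[C@@H]12
F8 | step 12 | (2Z)-enal from 15 | O=C/C=C\[C@H](CO[Si](C)(C)C(C)(C)C)[C@H](O[Si](C)(C)C(C)(C)C)CC[C@@](C)(O[Si](C)(C)C)CCOCc1ccc(OC)cc1
F9 | step 12 | methyl (2E,4Z)-dienoate from F8 | COC(=O)/C=C/C=C\[C@H](CO[Si](C)(C)C(C)(C)C)[C@H](O[Si](C)(C)C(C)(C)C)CC[C@@](C)(O[Si](C)(C)C)CCOCc1ccc(OC)cc1
F0 | step 28 | none | none
A1 | alternative 1 | C5 hydroperoxide of a trans-fused 13-nor-eudesman-12,6-olide (3-O-TBS, 8-O-benzyl, 15-acetate) | C1C(=O)O[C@H]2[C@]3(OO)[C@](C)(CC[C@@H](O[Si](C)(C)C(C)(C)C)[C@H]3COC(C)=O)C[C@@H](OCc4ccccc4)[C@@H]12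
A2 | alternative 1 | bridgehead ketal acetate of the 11-oxabicyclo[4.4.1]undecane lactone | C1C(=O)O[C@H]2[C@]3(OC(C)=O)O[C@](C)(CC[C@@H](O[Si](C)(C)C(C)(C)C)[C@H]3COC(C)=O)C[C@@H](OCc4ccccc4)[C@@H]12
A3 | alternative 2 | ring 1 oxepane C6 aldehyde carrying the (Z)-2-(bromomethyl)enoate with O8 as PMB ether | O=C[C@@H]1O[C@](C)(CC[C@@H](O[Si](C)(C)C(C)(C)C)[C@H]1COC(C)=O)C[C@@H](OCc2ccc(OC)cc2)/C=C(\CBr)C(=O)OC
A4 | alternative 2 | bicyclic α-methylene lactone with O8 as PMB ether | C=C1C(=O)O[C@H]2[C@@H]3O[C@](C)(CC[C@@H](O[Si](C)(C)C(C)(C)C)[C@H]3COC(C)=O)C[C@@H](OCc4ccc(OC)cc4)[C@@H]12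
A5 | alternative 3 | Cr(CO)3 complex of 2-methyl-6-{[(tert-butyldimethylsilyl)oxy]methyl}oxepin | CC1=CC=CC(CO[Si](C)(C)C(C)(C)C)=CO1.[Cr].[C-]#[O+].[C-]#[O+].[C-]#[O+]
A6 | alternative 3 | methyl (3E)-4-acetoxy-3-{1-[(tert-butyldimethylsilyl)oxy]ethenyl}but-3-enoate | CC(=O)O/C=C(CC(=O)OC)/C(=C)O[Si](C)(C)C(C)(C)C
A7 | alternative 3 | decomplexed [6+4] adduct, 11-oxabicyclo[4.4.1]undeca-2,4,8-triene | CC(=O)O[C@H]1[C@@H]2O[C@](C)(C=CC=C2CO[Si](C)(C)C(C)(C)C)CC(O[Si](C)(C)C(C)(C)C)=C1CC(=O)OC
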